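**Plan**

Numbering (longipinane): C-1 ring-B ketone, C-2=C-3 (C-12 is the methyl on C-3), C-4 and C-11 cyclobutane CH, C-5 cyclobutane CH bearing C-6 (CMe2), C-7 (angelate), C-8, C-9 (tiglate), C-10 cyclobutane C–Me. Ring A is the cyclobutane, ring B the cyclohexenone, ring C the seven-membered ring.
Cuts: first the two ester C–O bonds, then the C-9–O bond and the C-8=C-9 unsaturation back to longipin-2-ene-1,7-dione, then the C-9–C-10 bond, then the lactone-derived C-5–C-6 bond, last the two cyclobutane bonds C-4–C-10 and C-5–C-11.
Feature used: C-10, the methyl-bearing quaternary carbon of ring A, is bonded to C-9, the tiglate carbinol carbon of ring C. C-10 can therefore be a 1-methylcyclobutyl radical made from a carboxylic acid, and C-9 the terminal carbon of a vinyl ketone C-7(=O)–C-8=C-9 on the CMe2 arm at C-5.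
Forward: rings A and B form together by intramolecular vinylketene–alkene [2+2] cycloaddition of an 8-acyloxygeranic acid. The isobutyrate on the C-10 hydroxymethyl group then delivers C-6/C-7 to C-5 as a lactone, ring B is oxidised, the lactone is opened to vinyl ketone and acid, and ring C closes in the key step.
Stereochemistry: the relative configuration of C-4, C-5, C-10 and C-11 comes from the suprafacial cycloaddition and the lactone tether, and the absolute configuration from a lipase resolution of the ring-B allylic alcohol. C-9 is set by ligand-controlled copper-catalysed borylation, C-7 by 1,3-anti hydride delivery (Evans–Tishchenko), and the ester alkene geometries come from tiglaldehyde and angelic acid.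

Key step: step 14

Remarks on the chemistry (assumptions): compounds 7 and 9–14 are racemic and are drawn as the enantiomer that is carried on after step 9. The 2,3-geometry of geranic acid is lost in step 3, so an E/Z mixture would serve equally. The lipase is assumed to acetylate the (1R)-alcohol; if it prefers the (1S)-alcohol, the unreacted alcohol goes on and step 10 is unchanged.

**Route**

Step 1
Reactants: 1 (2E)-geranic acid
Product: 2 (2E,6E)-8-hydroxy-3,7-dimethylocta-2,6-dienoic acid
Conditions: SeO2 (cat.), tBuOOH, CH2Cl2, 0 °C to rt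
Reagents that add atoms: tert-butyl hydroperoxide, CC(C)(C)OO (terminal oxidant; the oxygen is passed on by catalytic selenium dioxide, O=[Se]=O)
Why: Catalytic SeO2 allylic oxidation (ene reaction then [2,3]-sigmatropic shift) attacks the electron-rich terminal trisubstituted alkene at its (E)-methyl group and leaves the electron-poor conjugated alkene alone, so the 6E geometry needed in step 3 is set here.

Step 2
Reactants: 2 (2E,6E)-8-hydroxy-3,7-dimethylocta-2,6-dienoic acid; 3 isobutyric anhydride
Product: 4 (2E,6E)-3,7-dimethyl-8-(2-methylpropanoyloxy)octa-2,6-dienoic acid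
Conditions: (iPrCO)2O, pyridine, DMAP (cat.), CH2Cl2, 0 °C to rt; then aq. NaHCO3, THF; H3O+
Reagents that add atoms: isobutyric anhydride 3, CC(C)C(=O)OC(=O)C(C)C
Why: DMAP-catalysed acylation of the primary allylic alcohol, with the mixed anhydride at the carboxyl group hydrolysed in the bicarbonate work-up; the isobutyrate is both protecting group and the future C-6/C-7 unit with its two methyl groups.

Step 3
Reactants: 4 (2E,6E)-3,7-dimethyl-8-(2-methylpropanoyloxy)octa-2,6-dienoic acid
Product: 7 rac-(7-methyl-2-methylidene-6-oxobicyclo[3.1.1]heptan-7-yl)methyl 2-methylpropanoate (acyloxymethyl anti; methyl syn to the three-carbon bridge), via acid chloride 5 (not isolated), via vinylketene 6 (not isolated)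
Conditions: (COCl)2, DMF (cat.), CH2Cl2, 0 °C to rt; evaporate; slow addition to Et3N, toluene, 110 °C, high dilution
Reagents that add atoms: none
Why: Intramolecular [2+2] cycloaddition of a vinylketene (from 1,4-dehydrochlorination of the enoyl chloride) with the trisubstituted alkene, in which the ketene carbonyl carbon bonds to the CH end and the α-carbon to the fully substituted end, giving the bridged bicyclo[3.1.1]heptan-6-one and not the fused isomer; suprafacial addition to the (6E)-alkene puts the acyloxymethyl group anti and the methyl group syn to the three-carbon bridge.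

Step 4
Reactants: 7 rac-(7-methyl-2-methylidene-6-oxobicyclo[3.1.1]heptan-7-yl)methyl 2-methylpropanoate; 8 methyl chlorooxoacetate
Product: 10 5-(methoxyoxalyloxy)-8-oxalongipin-3(12)-en-7-one (tertiary oxalate of the bridged hydroxy lactone; racemic), via lithium alkoxide 9 (not isolated)
Conditions: LDA, THF, −78 °C; then ClCOCO2Me, −78 to 0 °C
Reagents that add atoms: methyl chlorooxoacetate 8, COC(=O)C(Cl)=O
Why: Intramolecular aldol addition of the isobutyrate enolate to the strained, non-enolisable cyclobutanone, in which the ester hangs on the anti position of C-10 so that the enolate reaches C-5 only from that side and the C-5–C-6 bond forms anti to ring B within a seven-membered lactone (the 8-oxa analogue of ring C); the lithium alkoxide is acylated in the same flask so that it cannot revert.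

Step 5
Reactants: 10 5-(methoxyoxalyloxy)-8-oxalongipin-3(12)-en-7-one
Product: 11 8-oxalongipin-3(12)-en-7-one (racemic; H at C-5 syn to ring B)
Conditions: Bu3SnH, AIBN (cat.), toluene, 110 °C
Reagents that add atoms: none
Why: Radical deoxygenation of a tertiary alkyl methyl oxalate with Bu3SnH (Barton–McCombie type), where elimination is impossible (bridgehead and quaternary neighbours) and the lactone holds C-6 on the anti side, so the C-5 radical takes its hydrogen on the side of ring B and C-5 is set.

Step 6
Reactants: 11 8-oxalongipin-3(12)-en-7-one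
Product: 12 8-oxalongipin-2-en-7-one (racemic)
Conditions: RhCl3·3H2O (cat.), EtOH, 80 °C
Reagents that add atoms: none
Why: Rhodium hydride-mediated migration of the exocyclic double bond into the ring gives the more stable trisubstituted alkene, and it can move only toward C-2 because C-4 is a bridgehead, while the hindered pivalate-like lactone should resist ethanolysis.

Step 7
Reactants: 12 8-oxalongipin-2-en-7-one
Product: 13 8-oxalongipin-2-ene-1,7-dione (racemic)
Conditions: CrO3, 3,5-dimethylpyrazole, CH2Cl2, −20 °C
Reagents that add atoms: chromium trioxide, O=[Cr](=O)=O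
Why: Allylic oxidation with the CrO3–3,5-dimethylpyrazole complex at the only secondary allylic position (the oxidation that turns α-pinene into verbenone), C-4 being a bridgehead and the lactone inert.

Step 8
Reactants: 13 8-oxalongipin-2-ene-1,7-dione
Product: 14 rac-1-hydroxy-8-oxalongipin-2-en-7-one (hydroxyl cis to the C-10 bridge; drawn as 1R)
Conditions: NaBH4, CeCl3·7H2O, MeOH, −40 °C
Reagents that add atoms: none
Why: Luche 1,2-reduction, in which hydride attacks C-1 from the side of the C-5 bridge (only a hydrogen points there) and not past the C-10 methyl group, giving one diastereomer; the alcohol level masks the ring-B ketone for steps 10 and 11 and is the handle for resolution.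

Step 9
Reactants: 14 rac-1-hydroxy-8-oxalongipin-2-en-7-one; 15 vinyl acetate
Product: 16 (1R)-1-acetoxy-8-oxalongipin-2-en-7-one (single enantiomer)
Conditions: Burkholderia cepacia lipase (Amano PS), vinyl acetate, tBuOMe, 30 °C, stopped near 45% conversion; chromatography
Reagents that add atoms: vinyl acetate 15, C=COC(C)=O
Why: Lipase-catalysed kinetic resolution of a cyclic secondary allylic alcohol by irreversible transesterification, in which the empirical size rule (bridgehead C-11 large, vinylic C-2 medium) makes the (1R)-alcohol the fast one, and separation of acetate from unreacted alcohol fixes the absolute configuration of C-4, C-5, C-10 and C-11.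

Step 10
Reactants: 16 (1R)-1-acetoxy-8-oxalongipin-2-en-7-one
Product: 17 2-[4-hydroxy-6-(hydroxymethyl)-2,6-dimethylbicyclo[3.1.1]hept-2-en-7-yl]-2-methylpropanal (hydroxymethyl and C-7 side chain anti to the alkene bridge; in equilibrium with its seven-membered lactol)
Conditions: DIBAL-H (3.2 equiv), CH2Cl2, −78 °C; Rochelle salt
Reagents that add atoms: none
Why: DIBAL-H reduces the lactone to the aluminium hemiacetal, which is stable at −78 °C and gives the aldehyde (as its lactol tautomer) on work-up, and the same reagent removes the acetate reductively.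

Step 11
Reactants: 17 2-[4-hydroxy-6-(hydroxymethyl)-2,6-dimethylbicyclo[3.1.1]hept-2-en-7-yl]-2-methylpropanal; 18 vinylmagnesium bromide
Product: 19 4-[4-hydroxy-6-(hydroxymethyl)-2,6-dimethylbicyclo[3.1.1]hept-2-en-7-yl]-4-methylpent-1-en-3-ol (both epimers at the new carbinol carbon)
Conditions: CH2=CHMgBr (5 equiv), THF, −78 to 0 °C; aq. NH4Cl
Reagents that add atoms: vinylmagnesium bromide 18, C=C[Mg]Br
Why: Grignard addition to the non-enolisable neopentyl aldehyde released from the lactol by the basic reagent, with the two hydroxyl groups carried as magnesium alkoxides and the new carbinol centre removed again in step 12.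

Step 12
Reactants: 19 4-[4-hydroxy-6-(hydroxymethyl)-2,6-dimethylbicyclo[3.1.1]hept-2-en-7-yl]-4-methylpent-1-en-3-ol
Product: 20 2,6-dimethyl-7-(2-methyl-3-oxopent-4-en-2-yl)-4-oxobicyclo[3.1.1]hept-2-ene-6-carboxylic acid (carboxyl and C-7 side chain anti to the enone bridge)
Conditions: CrO3, H2SO4, acetone, H2O, 0 °C
Reagents that add atoms: water, O; chromium trioxide, O=[Cr](=O)=O
Why: Jones oxidation, in which the two secondary allylic alcohols go quickly to the ring-B enone and the vinyl ketone and the primary alcohol then goes to the acid through the aldehyde hydrate; the fast allylic oxidation keeps the C-7 hydroxyl from trapping the C-10 aldehyde as a lactol.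

Step 13
Reactants: 20 2,6-dimethyl-7-(2-methyl-3-oxopent-4-en-2-yl)-4-oxobicyclo[3.1.1]hept-2-ene-6-carboxylic acid; 21 N-hydroxyphthalimide
Product: 22 1,3-dioxoisoindolin-2-yl 2,6-dimethyl-7-(2-methyl-3-oxopent-4-en-2-yl)-4-oxobicyclo[3.1.1]hept-2-ene-6-carboxylate
Conditions: N-hydroxyphthalimide, DIC, DMAP (cat.), CH2Cl2, 0 °C to rt
Reagents that add atoms: N-hydroxyphthalimide 21, ON1C(=O)c2ccccc2C1=O
Why: Carbodiimide (Steglich-type) esterification to the redox-active N-acyloxyphthalimide under near-neutral conditions at low temperature, which spare the vinyl ketone.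

Step 14
Reactants: 22 1,3-dioxoisoindolin-2-yl 2,6-dimethyl-7-(2-methyl-3-oxopent-4-en-2-yl)-4-oxobicyclo[3.1.1]hept-2-ene-6-carboxylate
Product: 23 longipin-2-ene-1,7-dione
Conditions: graphite-felt cathode, sacrificial Zn anode, undivided cell, LiClO4 (0.1 M), DMF, H2O (10 equiv), constant current (about 2.2 F/mol), 5 mM, rt
Reagents that add atoms: none
Why: One-electron reduction of the N-acyloxyphthalimide at the cathode (it is reduced at a far less negative potential than either enone) is followed by N–O cleavage and loss of CO2 to give the 1-methylcyclobutyl radical at C-10, which adds to the terminal carbon C-9 of the tethered vinyl ketone; the α-keto radical is then reduced to the enolate and protonated by water. The closest known reaction type is the reductive decarboxylative Giese addition of tertiary N-acyloxyphthalimides to electron-poor alkenes under cathodic or photoredox conditions, run here intramolecularly. Ring C closes in the 7-endo-trig mode, the 6-exo alternative being disfavoured because it would bond a nucleophilic tertiary radical to the α-carbon of the enone. The new stereocentre C-10 is controlled by the substrate: the planar radical reaches the acceptor only through the lobe anti to ring B, on which the C-5 arm is held, so the methyl group stays syn to ring B whatever the configuration of the acid was. The step needs cyclisation to outrun intermolecular addition and hydrogen abstraction, which high dilution and the 1,3-diaxial proximity of C-10 and the arm on the cyclobutane should secure.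

Step 15
Reactants: 23 longipin-2-ene-1,7-dione
Product: 25 longipina-2,8-diene-1,7-dione, via silyl enol ether 24 (not isolated)
Conditions: LiHMDS, TMSCl, Et3N, THF, −78 °C; then Pd(OAc)2 (1.1 equiv), MeCN, rt
Reagents that add atoms: none
Why: Saegusa–Ito oxidation, in which C-8 is the only enolisable position of the ring-C ketone (C-6 is quaternary) and is deprotonated faster than the γ-methyl group of the ring-B enone, whose α′-position is a bridgehead, before palladium diacetate dehydrosilylates the enol ether.

Step 16
Reactants: 25 longipina-2,8-diene-1,7-dione; 26 bis(pinacolato)diboron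
Product: 27 9-(4,4,5,5-tetramethyl-1,3,2-dioxaborolan-2-yl)longipin-2-ene-1,7-dione (boron on the face of C-9 turned toward C-11)
Conditions: B2pin2, CuCl (5 mol%), NaOtBu (5 mol%), (R,SP)-Josiphos-type ferrocenyl bisphosphine (5 mol%; antipode chosen by trial of both), MeOH (2 equiv), THF, rt
Reagents that add atoms: bis(pinacolato)diboron 26, CC1(C)OB(OC1(C)C)B1OC(C)(C)C(C)(C)O1
Why: Copper-catalysed conjugate borylation (borylcopper addition, then protonation of the copper enolate by MeOH) at the disubstituted ring-C enone, the β,β-disubstituted ring-B enone being far slower; ring C lies close to the local mirror plane of the cyclobutane, so the substrate hardly distinguishes the two faces of C-9 and the chiral ligand should decide which one is borylated.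

Step 17
Reactants: 27 9-(4,4,5,5-tetramethyl-1,3,2-dioxaborolan-2-yl)longipin-2-ene-1,7-dione
Product: 28 (9R)-9-hydroxylongipin-2-ene-1,7-dione
Conditions: NaBO3·4H2O, THF/H2O, rt
Reagents that add atoms: sodium perborate, [Na+].[O-]OB=O
Why: Oxidation of the C–B bond with retention of configuration by mild, nearly neutral perborate, which should spare both enones and avoid β-elimination of the aldol.

Step 18
Reactants: 28 (9R)-9-hydroxylongipin-2-ene-1,7-dione; 29 tiglaldehyde [(E)-2-methylbut-2-enal]
Product: 30 (7R,9R)-7-hydroxy-9-tigloyloxylongipin-2-en-1-one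
Conditions: tiglaldehyde (6 equiv), SmI2 (0.3 equiv), THF, −10 °C
Reagents that add atoms: tiglaldehyde 29, C/C=C(\C)C=O
Why: Evans–Tishchenko reduction, in which the samarium-bound hemiacetal formed from the C-9 alkoxide and tiglaldehyde delivers hydride to C-7 through a six-membered transition state on the face of the C-9 oxygen, giving the 1,3-anti (trans) diol with the tiglate on O-9 and a free hydroxyl at C-7, without base and so without β-elimination.

Step 19
Reactants: 30 (7R,9R)-7-hydroxy-9-tigloyloxylongipin-2-en-1-one; 31 angelic acid [(Z)-2-methylbut-2-enoic acid]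
Product: 33 (4R,5S,7R,9R,10R,11R)-7-angeloyloxy-9-tigloyloxylongipin-2-en-1-one (CNP0236543.4), via mixed anhydride 32 (not isolated)
Conditions: angelic acid, 2,4,6-trichlorobenzoyl chloride, Et3N, toluene, rt; then 30, toluene, 80 °C
Reagents that add atoms: angelic acid 31, C/C=C(/C)C(=O)O
Why: Yamaguchi-type acylation through the mixed anhydride without a nucleophilic catalyst, conditions that transfer the (Z)-2-methylbut-2-enoyl group to hindered secondary alcohols without isomerisation to the tiglate, while the C-9 tiglate and both enones stay untouched.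

**Compound list**

1 | (2E)-geranic acid | CC(C)=CCC/C(C)=C/C(=O)O | starting material
2 | (2E,6E)-8-hydroxy-3,7-dimethylocta-2,6-dienoic acid | OC/C(C)=C/CC/C(C)=C/C(=O)O | intermediate
3 | isobutyric anhydride | CC(C)C(=O)OC(=O)C(C)C | starting material
4 | (2E,6E)-3,7-dimethyl-8-(2-methylpropanoyloxy)octa-2,6-dienoic acid | CC(C)C(=O)OC/C(C)=C/CC/C(C)=C/C(=O)O | intermediate
5 | acid chloride of 4 | CC(C)C(=O)OC/C(C)=C/CC/C(C)=C/C(Cl)=O | intermediate
6 | vinylketene, (6E)-7-methyl-3-methylidene-8-(2-methylpropanoyloxy)octa-1,6-dien-1-one | CC(C)C(=O)OC/C(C)=C/CCC(=C)C=C=O | intermediate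
7 | rac-(7-methyl-2-methylidene-6-oxobicyclo[3.1.1]heptan-7-yl)methyl 2-methylpropanoate, acyloxymethyl anti to the three-carbon bridge | CC(C)C(=O)OC[C@@]1(C)[C@@H]2CCC(=C)[C@H]1C2=O | intermediate
8 | methyl chlorooxoacetate | COC(=O)C(Cl)=O | starting material
9 | lithium alkoxide of rac-5-hydroxy-8-oxalongipin-3(12)-en-7-one | O=C1OC[C@@]2(C)[C@@H]3CCC(=C)[C@H]2[C@]3([O-])C1(C)C.[Li+] | intermediate
10 | rac-5-(methoxyoxalyloxy)-8-oxalongipin-3(12)-en-7-one | O=C1OC[C@@]2(C)[C@@H]3CCC(=C)[C@H]2[C@]3(OC(=O)C(=O)OC)C1(C)C | intermediate
11 | rac-8-oxalongipin-3(12)-en-7-one | O=C1OC[C@@]2(C)[C@@H]3CCC(=C)[C@H]2[C@@H]3C1(C)C | intermediate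
12 | rac-8-oxalongipin-2-en-7-one | O=C1OC[C@@]2(C)[C@@H]3CC=C(C)[C@H]2[C@@H]3C1(C)C | intermediate
13 | rac-8-oxalongipin-2-ene-1,7-dione | O=C1OC[C@@]2(C)[C@@H]3C(=O)C=C(C)[C@H]2[C@@H]3C1(C)C | intermediate
14 | rac-1-hydroxy-8-oxalongipin-2-en-7-one, hydroxyl cis to the C-10 bridge | O=C1OC[C@@]2(C)[C@@H]3[C@H](O)C=C(C)[C@H]2[C@@H]3C1(C)C | intermediate
15 | vinyl acetate | C=COC(C)=O | starting material
16 | (1R)-1-acetoxy-8-oxalongipin-2-en-7-one | O=C1OC[C@@]2(C)[C@@H]3[C@H](OC(C)=O)C=C(C)[C@H]2[C@@H]3C1(C)C | intermediate
17 | 2-[4-hydroxy-6-(hydroxymethyl)-2,6-dimethylbicyclo[3.1.1]hept-2-en-7-yl]-2-methylpropanal | OC[C@@]1(C)[C@@H]2[C@H](O)C=C(C)[C@H]1[C@@H]2C(C)(C)C=O | intermediate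
18 | vinylmagnesium bromide | C=C[Mg]Br | starting material
19 | 4-[4-hydroxy-6-(hydroxymethyl)-2,6-dimethylbicyclo[3.1.1]hept-2-en-7-yl]-4-methylpent-1-en-3-ol, both carbinol epimers | OC[C@@]1(C)[C@@H]2[C@H](O)C=C(C)[C@H]1[C@@H]2C(C)(C)C(O)C=C | intermediate
20 | 2,6-dimethyl-7-(2-methyl-3-oxopent-4-en-2-yl)-4-oxobicyclo[3.1.1]hept-2-ene-6-carboxylic acid | O=C(O)[C@@]1(C)[C@@H]2C(=O)C=C(C)[C@H]1[C@@H]2C(C)(C)C(=O)C=C | intermediate
21 | N-hydroxyphthalimide | ON1C(=O)c2ccccc2C1=O | starting material
22 | N-hydroxyphthalimide ester of 20 (key-step precursor) | O=C(ON1C(=O)c2ccccc2C1=O)[C@@]3(C)[C@@H]4C(=O)C=C(C)[C@H]3[C@@H]4C(C)(C)C(=O)C=C | intermediate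
23 | longipin-2-ene-1,7-dione (key-step product) | O=C1CC[C@@]2(C)[C@@H]3C(=O)C=C(C)[C@H]2[C@@H]3C1(C)C | intermediate
24 | 7-(trimethylsilyloxy)longipina-2,7-dien-1-one | C[Si](C)(C)OC1=CC[C@@]2(C)[C@@H]3C(=O)C=C(C)[C@H]2[C@@H]3C1(C)C | intermediate
25 | longipina-2,8-diene-1,7-dione | O=C1C=C[C@@]2(C)[C@@H]3C(=O)C=C(C)[C@H]2[C@@H]3C1(C)C | intermediate
26 | bis(pinacolato)diboron | CC1(C)OB(OC1(C)C)B1OC(C)(C)C(C)(C)O1 | starting material
27 | 9-(pinacolboryl)longipin-2-ene-1,7-dione, boron on the C-11 face | O=C1C[C@@H](B4OC(C)(C)C(C)(C)O4)[C@@]2(C)[C@@H]3C(=O)C=C(C)[C@H]2[C@@H]3C1(C)C | intermediate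
28 | (9R)-9-hydroxylongipin-2-ene-1,7-dione | O=C1C[C@@H](O)[C@@]2(C)[C@@H]3C(=O)C=C(C)[C@H]2[C@@H]3C1(C)C | intermediate
29 | tiglaldehyde, (E)-2-methylbut-2-enal | C/C=C(\C)C=O | starting material
30 | (7R,9R)-7-hydroxy-9-tigloyloxylongipin-2-en-1-one | O[C@@H]1C[C@@H](OC(=O)/C(C)=C/C)[C@@]2(C)[C@@H]3C(=O)C=C(C)[C@H]2[C@@H]3C1(C)C | intermediate
31 | angelic acid, (Z)-2-methylbut-2-enoic acid | C/C=C(/C)C(=O)O | starting material
32 | angelic 2,4,6-trichlorobenzoic mixed anhydride | C/C=C(/C)C(=O)OC(=O)c1c(Cl)cc(Cl)cc1Cl | intermediate
33 | (4R,5S,7R,9R,10R,11R)-7-angeloyloxy-9-tigloyloxylongipin-2-en-1-one, CNP0236543.4 | C/C=C(/C)C(=O)O[C@@H]1C[C@@H](OC(=O)/C(C)=C/C)[C@@]2(C)[C@@H]3C(=O)C=C(C)[C@H]2[C@@H]3C1(C)C | target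

**Step count and risks**

Total step count: 19. Longest linear sequence: 19 steps from geranic acid (all other inputs are commercial reagents).

Step 14 is the most likely to fail. The C-10 radical may be intercepted before ring closure, by hydrogen abstraction or by addition to the vinyl ketone of a second molecule, and the enones may be reduced at the electrode once the ester is used up. The fallback sets out from acid 20 and generates the same radical oxidatively in homogeneous dilute solution: Ir[dF(CF3)ppy]2(dtbbpy)PF6 (cat.), K2HPO4, DMF, blue light. The carboxylate is oxidised by the excited photocatalyst, loses CO2, and the radical cyclises onto the vinyl ketone. The reduced photocatalyst then turns the α-keto radical into the enolate, which is protonated. This photoredox decarboxylative conjugate addition of free carboxylic acids is known chemistry, needs no activated ester, and comes back to the route at 23.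

Step 4 is the second risk. The amide base may add to or reduce the strained, non-enolisable cyclobutanone, or the aldolate may revert or fragment before it is acylated. The fallback sets out from 7 and forms the enolate reductively under non-basic conditions. K2CO3 in MeOH removes the isobutyrate to give the hydroxy ketone F1. 2-Bromo-2-methylpropanoyl bromide and pyridine give the bromo ester F2. SmI2 (2.2 equiv) in THF at −78 °C then effects an intramolecular Reformatsky reaction, a closure known for seven-membered and larger lactones, to give the hydroxy lactone F3. Acylation of F3 with methyl chlorooxoacetate, DMAP and Et3N returns to the route at 10.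

Step 9 is the third risk. The enzyme may accept the hindered alcohol only slowly or with poor discrimination between the enantiomers. The fallback sets out from 14 and resolves through covalent diastereomers. Esterification with (S)-O-methylmandelic acid (DCC, DMAP, CH2Cl2) gives the ester of the (1R)-alcohol F4 and the diastereomeric ester of the (1S)-alcohol F5, which are separated by chromatography or crystallisation. Methanolysis of F4 (K2CO3, MeOH, rt; the pivalate-like lactone should survive) gives the resolved (1R)-alcohol F6. F6 enters step 10 with 2.2 equiv of DIBAL-H and comes back to the route at 17.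

Further compounds
F0 | step 14 | none | none
F1 | step 4 | rac-7-(hydroxymethyl)-7-methyl-2-methylidenebicyclo[3.1.1]heptan-6-one | OC[C@@]1(C)[C@@H]2CCC(=C)[C@H]1C2=O
F2 | step 4 | rac-(7-methyl-2-methylidene-6-oxobicyclo[3.1.1]heptan-7-yl)methyl 2-bromo-2-methylpropanoate | CC(C)(Br)C(=O)OC[C@@]1(C)[C@@H]2CCC(=C)[C@H]1C2=O
F3 | step 4 | rac-5-hydroxy-8-oxalongipin-3(12)-en-7-one | O=C1OC[C@@]2(C)[C@@H]3CCC(=C)[C@H]2[C@]3(O)C1(C)C
F4 | step 9 | (S)-O-methylmandelate of (1R)-1-hydroxy-8-oxalongipin-2-en-7-one | O=C1OC[C@@]2(C)[C@@H]3[C@H](OC(=O)[C@@H](OC)c4ccccc4)C=C(C)[C@H]2[C@@H]3C1(C)C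
F5 | step 9 | (S)-O-methylmandelate of the (1S)-alcohol, the diastereomer that is removed | O=C1OC[C@]2(C)[C@H]3[C@@H](OC(=O)[C@@H](OC)c4ccccc4)C=C(C)[C@@H]2[C@H]3C1(C)C
F6 | step 9 | (1R)-1-hydroxy-8-oxalongipin-2-en-7-one, single enantiomer | O=C1OC[C@@]2(C)[C@@H]3[C@H](O)C=C(C)[C@H]2[C@@H]3C1(C)C
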